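All runs are calculated with made-up constants; the scatter is artificial.

The constants of the proposed steps were hidden from me, so I looked for a number the readings give without them. Let ρ be partner charged per substrate charged, left-handed and right-handed together.

| setting | south-east | north-west | south | midnight | spring | noon |
|---|---|---|---|---|---|---|
| left-handed substrate | 0.050 M | 0.050 M | 0.050 M | 0.050 M | 0.050 M | 0.050 M |
| right-handed substrate | 0.050 M | 0.050 M | 0.050 M | 0.050 M | 0.050 M | 0.050 M |
| partner | 0.028 M | 0.11 M | 0.055 M | 0.0550 M | 0.0550 M | 0.0550 M |
| catalyst | 7 mM | 7 mM | 3.5 mM | 7.0 mM | 7.0 mM | 7.0 mM |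
| temperature | −10 °C | 10 °C | −10 °C | −5 °C | 25 °C |  |
| remark | run made earlier | run made earlier | run made earlier |  |  | at 25 °C until 20 min, from then on at −5 °C |
| time |  |  |  | 25 min | 25 min | 25 min |

| run | time / min | left-handed product / % | left-handed substrate / % |
|---|---|---|---|
| south-east | 2.00 | 1.0 | 50.3 |
| south-east | 5.00 | 2.5 | 49.2 |
| south-east | 10.0 | 4.4 | 47.9 |
| south-east | 15.0 | 5.5 | 44.0 |
| south-east | 20.0 | 5.0 | 42.8 |
| north-west | 0.667 | 6.7 | 45.3 |
| north-west | 1.33 | 10.6 | 40.2 |
| north-west | 3.00 | 15.6 | 36.3 |
| north-west | 5.00 | 18.4 | 30.4 |
| north-west | 10.0 | 21.2 | 28.2 |
| south | 4.00 | 2.3 | 47.8 |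
| south | 8.00 | 2.2 | 45.8 |
| south | 12.0 | 5.8 | 44.9 |
| south | 15.0 | 5.6 | 44.7 |
| south | 20.0 | 8.3 | 43.9 |

(each reading ± 1 percentage point)

1. the best flask by amount of left-handed product, in percent of the left-handed substrate and right-handed substrate together charged; "all alike" if 1.5 percentage points covers them all (midnight / spring / noon / all alike)
2. amount of left-handed product at the end, in percent of the left-handed substrate and right-handed substrate together charged, midnight
3. amount of left-handed product at the end, in percent of the left-handed substrate and right-handed substrate together charged, spring
4. amount of left-handed product at the end, in percent of the left-handed substrate and right-handed substrate together charged, noon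

- catalyst is single-handed; left-handed substrate and right-handed substrate are mirror images of each other, charged as a racemate, each of them at the stated concentration
- steps that have been proposed: partner -> decomposed reagent; partner + catalyst + right-handed substrate -> catalyst + right-handed product; partner + catalyst + left-handed substrate -> catalyst + left-handed product; partner <-> dormant form

North-west, slowing, stood at 21.2% at its last reading with ρ = 1.10, and dividing the two gave

φ = 0.193

This is the partner's yield: left-handed product made per partner charged, both counted against the substrate charged. South-east, at ρ = 0.280, gave 0.196. I then compared the two runs in common logarithms, north-west against south-east: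

making per partner, from the first slopes: +0.709
lifetime, late reading over first slope: −0.717

These nearly cancel, which says the two φ over again and is no second test, and I took the product as φρ. With ρ = 0.550, that made 10.6% for spring and noon.

Was one number enough? South had half the catalyst of south-east. If making scales with catalyst, south should have come to 5.40%, but its last reading was 8.3%, which is more, against a scatter of 1 percentage point. Scaled to full catalyst, that reading gives a cold φ of 0.302. So I put midnight between 10.8% and 16.6%, and leaned towards it as best.

The forecast differed and said all alike: midnight 13% (10.5% to 16%), spring 12.5% (9.5% to 16%), noon 13% (10% to 19%), holding that “The yield therefore depends little on temperature”.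

The best flask was midnight: midnight gave 15.7%, spring 11.2%, noon 10.6%. The gap between midnight and spring is wider than the margin, so the call of all alike did not stand, though the forecast's three figures lay within tolerance. After 25.0 min, midnight held 18% of its partner free and spring, with partner as limiting reagent, 1.3%, while the dormant form stood at 0.0163 M in midnight and 0.0275 M in spring. Divided by ρ, midnight's yield is 0.285, inside my cold span, and spring's is 0.204, close to north-west's φ.

    partner → decomposed reagent (k = 0.170 min⁻¹, Ea = 95.0 kJ mol⁻¹)
    partner + catalyst + right-handed substrate → catalyst + right-handed product (k = 420 L² mol⁻² min⁻¹, Ea = 43.0 kJ mol⁻¹)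
    partner + catalyst + left-handed substrate → catalyst + left-handed product (k = 710 L² mol⁻² min⁻¹, Ea = 47.0 kJ mol⁻¹)
    partner ⇌ dormant form (K = 28.0, k = 1.20 min⁻¹, Ea = 85.0 kJ mol⁻¹, ΔH = −27.0 kJ mol⁻¹)
    (constants at 25 °C)

A further flask, spring with 0.22 M of partner, has ρ = 2.20, so φ gives 42.5%. The simulation gives 33.3%, lower, with 33% of the charged left-handed substrate left.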